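**Plan**
1. Retrosynthesis (coumarin A = ether-linked end unit, B = central 3-aryloxy-7-hydroxycoumarin, C = 8-linked 7-hydroxycoumarin): the C8–C8′ biaryl bond between B and C is cut first, after the two 7-oxygens beside it are tied through one silicon atom. Next the pyranone of ring B is opened at its lactone C–O and C3=C4 bonds (Perkin), and last the O–CH2 ether bond to ring A.
2. Forward: umbelliferone is O-alkylated and saponified, the pyranone of ring B is built on the aryloxyacetic acid, and C8 is iodinated. Umbelliferone itself is iodinated at C8′, the two iodophenols are clipped as a mixed di-tert-butylsilylene diether, copper closes the biaryl bond and HF removes silicon.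
3. Enabling feature: each carbon of the new bond lies between the phenolic O7 and the lactone O1 of a 7-hydroxycoumarin. Each 7-OH therefore steers iodine to its C8 and then anchors an O7–Si–O7′ bridge, so the hindered tetra-ortho-substituted coupling becomes closure of a seven-membered 1,3,2-dioxasilepine.
4. Stereochemistry: the target has no stereocentre; nothing has to be controlled.

Key step: step 7

Remark: the target SMILES fixes no sense of the C8–C8′ axis, so the axis is formed without control.

**Step 1**
Reactants: 1 umbelliferone (7-hydroxy-2H-chromen-2-one); 2 ethyl bromoacetate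
Product: 3 ethyl 2-[(2-oxo-2H-chromen-7-yl)oxy]acetate
Conditions: K2CO3, acetone, reflux
Reagents that add atoms: none
Why: Williamson ether synthesis, in which the phenoxide of the acidic 7-OH is the only nucleophile, the α-bromo ester is a fast SN2 electrophile and the lactone is untouched by carbonate in acetone.

**Step 2**
Reactants: 3 ethyl 2-[(2-oxo-2H-chromen-7-yl)oxy]acetate
Product: 4 2-[(2-oxo-2H-chromen-7-yl)oxy]acetic acid
Conditions: NaOH, THF–H2O, 0 °C → rt; then aq. HCl to pH 1
Reagents that add atoms: sodium hydroxide, [Na+].[OH-]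
Why: Ester saponification, in which any lactone opened by hydroxide is the cis-coumarinate and should reclose on acidification, so that the intact coumarin acid is expected.

**Step 3**
Reactants: 4 2-[(2-oxo-2H-chromen-7-yl)oxy]acetic acid; 5 2,4-dihydroxybenzaldehyde
Product: 6 2-oxo-3-[(2-oxo-2H-chromen-7-yl)oxy]-2H-chromen-7-yl acetate
Conditions: Ac2O, Et3N, 120 °C
Reagents that add atoms: acetic anhydride, CC(=O)OC(C)=O
Why: Perkin condensation (Oglialoro variant), in which the mixed anhydride of 4 acylates the ortho-hydroxyl of 5, intramolecular aldol addition of the activated OCH2 group to the aldehyde and dehydration close the pyranone of ring B with the aryloxy group at C3, and the para-hydroxyl is acetylated in the same pot.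

**Step 4**
Reactants: 6 2-oxo-3-[(2-oxo-2H-chromen-7-yl)oxy]-2H-chromen-7-yl acetate
Product: 8 7-hydroxy-8-iodo-3-[(2-oxo-2H-chromen-7-yl)oxy]-2H-chromen-2-one, via edgeworin 7 (not isolated)
Conditions: conc. aq. NH3, dioxane, rt; then I2 (1.0 equiv), KI, H2O, 0 °C → rt; aq. HCl
Reagents that add atoms: iodine, II
Why: Aminolysis of the aryl acetate followed by electrophilic aromatic iodination of the phenoxide, which in 7-hydroxycoumarins should go to C8, the ortho carbon between O7 and O1, while ring A, a neutral aryl ether, stays inert.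

**Step 5**
Reactants: 1 umbelliferone
Product: 9 7-hydroxy-8-iodo-2H-chromen-2-one
Conditions: I2 (1.0 equiv), KI, 20% aq. NH3, rt; aq. HCl
Reagents that add atoms: iodine, II
Why: Electrophilic aromatic iodination of the ammonium phenoxide, for which the 2-naphthol-like bond fixation of the 7-hydroxycoumarin makes C8 the preferred ortho position.

**Step 6**
Reactants: 9 7-hydroxy-8-iodo-2H-chromen-2-one; 8 7-hydroxy-8-iodo-3-[(2-oxo-2H-chromen-7-yl)oxy]-2H-chromen-2-one
Product: 11 di-tert-butyl[(8-iodo-2-oxo-2H-chromen-7-yl)oxy]({8-iodo-2-oxo-3-[(2-oxo-2H-chromen-7-yl)oxy]-2H-chromen-7-yl}oxy)silane, via silyl triflate 10 (not isolated)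
Conditions: tBu2Si(OTf)2 (1.0 equiv), 2,6-lutidine, DMF, −40 → 0 °C (9 added slowly); then 8, imidazole, 50 °C
Reagents that add atoms: di-tert-butylsilyl bis(trifluoromethanesulfonate), CC(C)(C)[Si](OS(=O)(=O)C(F)(F)F)(OS(=O)(=O)C(F)(F)F)C(C)(C)C
Why: Stepwise O-silylation (silyl ether formation) with a bifunctional silyl bis-triflate, in which the first triflate is displaced in the cold and the second, slowed by the two tert-butyl groups, only on warming with the second phenol, so that the mixed bis(aryloxy)silane should result.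

**Step 7**
Reactants: 11 di-tert-butyl[(8-iodo-2-oxo-2H-chromen-7-yl)oxy]({8-iodo-2-oxo-3-[(2-oxo-2H-chromen-7-yl)oxy]-2H-chromen-7-yl}oxy)silane
Product: 12 7,7′-O,O′-(di-tert-butylsilanediyl)triumbelletin (the 8,8′-bicoumarin whose two 7-oxygens are bridged by tBu2Si in a seven-membered 1,3,2-dioxasilepine ring; ring B carries the 3-(coumarin-7-yloxy) group)
Conditions: activated Cu bronze (10 equiv), degassed DMF (5 mM), 130 °C
Reagents that add atoms: none
Why: Intramolecular Ullmann biaryl coupling: copper metal inserts into one C8–I bond to give an aryl copper species of monovalent copper, this adds across the second C–I bond held beside it by the O7–Si–O7′ bridge, and the diaryl intermediate of trivalent copper collapses by reductive elimination to the C8–C8′ bond and CuI. The closest known reaction type is the tether-directed intramolecular Ullmann coupling of two aryl iodides, the classical entry to tetra-ortho-substituted, ortho-oxygenated biaryls, carried here by a bis(aryloxy)silane bridge of the kind known to template ring-closing biaryl formation under palladium catalysis. The only ring closed is the seven-membered dibenzo-1,3,2-dioxasilepine, formed by C–C reductive elimination from an eight-membered cupracycle, and no stereocentre arises, the axis being formed as a racemate. The step needs cross-selectivity (B with C, no B–B or C–C dimer) and site selectivity (C8 and C8′, not C6 or C6′): the bridge and high dilution secure the first, and the two iodine atoms, each placed between O7 and O1 in steps 4 and 5, secure the second. The lactones, the diaryl ether and the hindered silyl diether offer nothing that copper attacks under these neutral, base-free conditions.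

**Step 8**
Reactants: 12 7,7′-O,O′-(di-tert-butylsilanediyl)triumbelletin
Product: 13 triumbelletin
Conditions: HF·pyridine, THF–pyridine, 0 °C → rt
Reagents that add atoms: none
Why: Fluoride-mediated desilylation, in which formation of two strong Si–F bonds should release both phenols while the lactones and the diaryl ether are inert to buffered HF.

**Compound list**
1 | umbelliferone (7-hydroxy-2H-chromen-2-one) | O=c1ccc2ccc(O)cc2o1 | starting material
2 | ethyl bromoacetate | CCOC(=O)CBr | starting material
3 | ethyl 2-[(2-oxo-2H-chromen-7-yl)oxy]acetate | CCOC(=O)COc1ccc2ccc(=O)oc2c1 | intermediate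
4 | 2-[(2-oxo-2H-chromen-7-yl)oxy]acetic acid | OC(=O)COc1ccc2ccc(=O)oc2c1 | intermediate
5 | 2,4-dihydroxybenzaldehyde | O=Cc1ccc(O)cc1O | starting material
6 | 2-oxo-3-[(2-oxo-2H-chromen-7-yl)oxy]-2H-chromen-7-yl acetate | CC(=O)Oc1ccc2cc(Oc3ccc4ccc(=O)oc4c3)c(=O)oc2c1 | intermediate
7 | edgeworin, 7-hydroxy-3-[(2-oxo-2H-chromen-7-yl)oxy]-2H-chromen-2-one | Oc1ccc2cc(Oc3ccc4ccc(=O)oc4c3)c(=O)oc2c1 | intermediate
8 | 7-hydroxy-8-iodo-3-[(2-oxo-2H-chromen-7-yl)oxy]-2H-chromen-2-one | Oc1ccc2cc(Oc3ccc4ccc(=O)oc4c3)c(=O)oc2c1I | intermediate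
9 | 7-hydroxy-8-iodo-2H-chromen-2-one | O=c1ccc2ccc(O)c(I)c2o1 | intermediate
10 | di-tert-butyl[(8-iodo-2-oxo-2H-chromen-7-yl)oxy]silyl trifluoromethanesulfonate | CC(C)(C)[Si](Oc1ccc2ccc(=O)oc2c1I)(OS(=O)(=O)C(F)(F)F)C(C)(C)C | intermediate
11 | di-tert-butyl[(8-iodo-2-oxo-2H-chromen-7-yl)oxy]({8-iodo-2-oxo-3-[(2-oxo-2H-chromen-7-yl)oxy]-2H-chromen-7-yl}oxy)silane | CC(C)(C)[Si](Oc1ccc2ccc(=O)oc2c1I)(Oc1ccc2cc(Oc3ccc4ccc(=O)oc4c3)c(=O)oc2c1I)C(C)(C)C | intermediate
12 | 7,7′-O,O′-(di-tert-butylsilanediyl)triumbelletin | CC(C)(C)[Si]1(C(C)(C)C)Oc2ccc3ccc(=O)oc3c2-c2c(O1)ccc3cc(Oc4ccc5ccc(=O)oc5c4)c(=O)oc23 | intermediate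
13 | triumbelletin | O=c1ccc2ccc(Oc3cc4ccc(O)c(-c5c(O)ccc6ccc(=O)oc56)c4oc3=O)cc2o1 | target

**Totals**
Total step count: 8. Longest linear sequence: 7 steps (steps 1, 2, 3, 4, 6, 7 and 8, from umbelliferone).

**Steps most likely to fail**

Step 7. Copper insertion into the two doubly flanked C–I bonds may be slow, so that hydrodeiodination, intermolecular coupling or thermal loss of the silylene bridge outruns ring closure. The fallback drops the tether and joins the halves by an intermolecular Suzuki–Miyaura coupling of protected monomers; it sets out from 9 and 8 and comes back to the route at 13. Compound 9 is protected (MOMCl, iPr2NEt, CH2Cl2) as 8-iodo-7-(methoxymethoxy)-2H-chromen-2-one F1. Miyaura borylation of F1 (B2pin2, PdCl2(dppf), KOAc, dioxane, 90 °C) should give 7-(methoxymethoxy)-8-(4,4,5,5-tetramethyl-1,3,2-dioxaborolan-2-yl)-2H-chromen-2-one F2. Compound 8 is protected in the same way as 8-iodo-7-(methoxymethoxy)-3-[(2-oxo-2H-chromen-7-yl)oxy]-2H-chromen-2-one F3. Coupling of F2 with F3 (Pd(OAc)2, SPhos, K3PO4, toluene–H2O, 100 °C, acidic work-up to reclose any opened lactone) should give 7,7′-bis-O-(methoxymethyl)triumbelletin F4, and HCl in MeOH at 50 °C removes both acetals to give 13.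

Step 6. Exchange of aryloxy groups at silicon may give the symmetrical diethers, or the second silylation may stall between the two ortho-iodo phenols. The fallback builds the bridge from a monofunctional hydrosilane that cannot react twice; it sets out from 9 and comes back at 11. Compound 9 with tBu2SiHCl and imidazole in DMF should give the isolable di-tert-butyl[(8-iodo-2-oxo-2H-chromen-7-yl)oxy]silane F5. After purification, NBS in CH2Cl2 at 0 °C converts Si–H into Si–Br to give bromodi-tert-butyl[(8-iodo-2-oxo-2H-chromen-7-yl)oxy]silane F6, which is treated directly with 8 and imidazole in DMF at 50 °C to give 11.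

Step 4. Iodination may also occur at C6 or twice, and the phenoxide may stay partly acetylated. The fallback brings the iodine in with the arene, where its position is unambiguous; it sets out from 4 and comes back at 8. 2-Iodobenzene-1,3-diol F7 is formylated (Vilsmeier–Haack: POCl3, DMF, MeCN, 0 °C → rt, then H2O) at the only activated position to give 2,4-dihydroxy-3-iodobenzaldehyde F8. Perkin condensation of F8 with 4 (Ac2O, Et3N, 120 °C) should give 8-iodo-2-oxo-3-[(2-oxo-2H-chromen-7-yl)oxy]-2H-chromen-7-yl acetate F9, and aqueous NH3 in dioxane cleaves the acetate to give 8.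

**Further compounds**
F1 | step 7 | 8-iodo-7-(methoxymethoxy)-2H-chromen-2-one | COCOc1ccc2ccc(=O)oc2c1I
F2 | step 7 | 7-(methoxymethoxy)-8-(4,4,5,5-tetramethyl-1,3,2-dioxaborolan-2-yl)-2H-chromen-2-one | COCOc1ccc2ccc(=O)oc2c1B1OC(C)(C)C(C)(C)O1
F3 | step 7 | 8-iodo-7-(methoxymethoxy)-3-[(2-oxo-2H-chromen-7-yl)oxy]-2H-chromen-2-one | COCOc1ccc2cc(Oc3ccc4ccc(=O)oc4c3)c(=O)oc2c1I
F4 | step 7 | 7,7′-bis-O-(methoxymethyl)triumbelletin | COCOc1ccc2ccc(=O)oc2c1-c1c(OCOC)ccc2cc(Oc3ccc4ccc(=O)oc4c3)c(=O)oc12
F5 | step 6 | di-tert-butyl[(8-iodo-2-oxo-2H-chromen-7-yl)oxy]silane | CC(C)(C)[SiH](Oc1ccc2ccc(=O)oc2c1I)C(C)(C)C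
F6 | step 6 | bromodi-tert-butyl[(8-iodo-2-oxo-2H-chromen-7-yl)oxy]silane | CC(C)(C)[Si](Br)(Oc1ccc2ccc(=O)oc2c1I)C(C)(C)C
F7 | step 4 | 2-iodobenzene-1,3-diol | Oc1cccc(O)c1I
F8 | step 4 | 2,4-dihydroxy-3-iodobenzaldehyde | O=Cc1ccc(O)c(I)c1O
F9 | step 4 | 8-iodo-2-oxo-3-[(2-oxo-2H-chromen-7-yl)oxy]-2H-chromen-7-yl acetate | CC(=O)Oc1ccc2cc(Oc3ccc4ccc(=O)oc4c3)c(=O)oc2c1I
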